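**Plan**

- Retrosynthesis: cut the acetyl C–O bond (alcohol 6). Return C7–OH to the C7 ketone, which deliberately erases both stereocentres (racemic ketone 4). Cut the C8–O(aryl) bond (bromoketone 2 + phenol 3), then the C8–Br bond (propiophenone 1).
- Forward: brominate C8 of 1, join the chain to the 4-allyl-2,6-dimethoxyphenyl ring through oxygen by SN2, reduce C7=O under dynamic kinetic resolution, acetylate.
- Enabling feature: in 4 the C8–H lies between the C7 carbonyl (conjugated to the trimethoxyphenyl ring) and the oxygen of the 4-allyl-2,6-dimethoxyphenoxy ring. It is therefore configurationally labile, and the two enantiomers of 4 interconvert through enol 5.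
- Stereochemistry: C7 comes from the (S,S)-Ru transfer-hydrogenation catalyst (facial control). C8 comes from selection between the equilibrating ketone enantiomers (polar Felkin–Anh), which should funnel the racemate into the threo (7R,8R) alcohol.
- The allyl group is never exposed to H2/heterogeneous metal or to strong base.

Key step: step 3

Remark (assumption): C7 is the benzylic carbon, C8 the aryloxy-bearing carbon and C9 its methyl group. The target is the threo (7R,8R) isomer. Compounds 1 and 3 are taken as catalogue compounds.

**Step 1**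
Reactants: 1 1-(3,4,5-trimethoxyphenyl)propan-1-one
Product: 2 rac-2-bromo-1-(3,4,5-trimethoxyphenyl)propan-1-one
Conditions: CuBr2 (2.1 equiv), EtOAc/CHCl3 1:1, reflux
Reagents that add atoms: copper(II) bromide, [Cu+2].[Br-].[Br-]
Why: Copper(II) bromide α-bromination of an aryl ketone through its copper-bound enol should halogenate C8 only and leave the electron-rich ring untouched; the new centre is racemic, which is intended.

**Step 2**
Reactants: 2 rac-2-bromo-1-(3,4,5-trimethoxyphenyl)propan-1-one; 3 4-allyl-2,6-dimethoxyphenol
Product: 4 rac-2-(4-allyl-2,6-dimethoxyphenoxy)-1-(3,4,5-trimethoxyphenyl)propan-1-one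
Conditions: K2CO3 (1.5 equiv), acetone, reflux
Reagents that add atoms: none
Why: Williamson ether synthesis, in which the phenoxide of 3 (ortho and para positions blocked, so only O-alkylation) displaces the carbonyl-activated secondary bromide by SN2; C8 stays racemic, as the key step requires.

**Step 3**
Reactants: 4 rac-2-(4-allyl-2,6-dimethoxyphenoxy)-1-(3,4,5-trimethoxyphenyl)propan-1-one
Product: 6 (1R,2R)-2-(4-allyl-2,6-dimethoxyphenoxy)-1-(3,4,5-trimethoxyphenyl)propan-1-ol, via enol 2-(4-allyl-2,6-dimethoxyphenoxy)-1-(3,4,5-trimethoxyphenyl)prop-1-en-1-ol 5 (not isolated)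
Conditions: RuCl[(S,S)-TsDPEN](p-cymene) (1 mol %), HCO2H (3 equiv), DBU (4 equiv), DMF, 40 °C
Reagents that add atoms: none
Why: DBU should reversibly remove the C8–H of 4 (acidified by C7=O and the aryloxy oxygen) to give achiral enol(ate) 5, so that (R)- and (S)-4 interconvert while the 18-electron Ru–H/N–H catalyst transfers hydride and proton to C7=O through an outer-sphere six-membered transition state (Noyori–Ikariya asymmetric transfer hydrogenation under dynamic kinetic resolution). The closest known reactions are the conversion of racemic benzoin into (R,R)-hydrobenzoin and of α-alkoxy β-keto esters into syn-diol monoethers with this catalyst family, and the base-mediated dynamic hydrogenation of α-aryloxy ketones; no ring is closed. C7 is set by the catalyst: the (S,S) complex holds the trimethoxyphenyl ring under the η6-cymene (CH/π contact) and delivers hydride to the face that makes acetophenone (S), which here is 7R because C8 outranks the aryl group. C8 is set by selection between the equilibrating enantiomers: the saturated Ru centre cannot chelate, so a polar Felkin–Anh arrangement should apply, with the C8–OAr bond anti to the incoming hydride and the hydride passing C8–H rather than C8–CH3, and only (R)-4 can adopt it on the catalyst-preferred face, leading to the threo (7R,8R) alcohol. The step needs racemisation to outpace reduction of the mismatched (S)-ketone, which free DBU and the slow, irreversible formate reduction should secure, and product 6 can no longer epimerise at C8. It also needs C=O over C=C selectivity, which the coordinatively saturated hydride secures because the allyl group cannot bind to ruthenium.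

**Step 4**
Reactants: 6 (1R,2R)-2-(4-allyl-2,6-dimethoxyphenoxy)-1-(3,4,5-trimethoxyphenyl)propan-1-ol
Product: 7 (1R,2R)-2-(4-allyl-2,6-dimethoxyphenoxy)-1-(3,4,5-trimethoxyphenyl)propyl acetate
Conditions: Ac2O, pyridine, DMAP (cat.), CH2Cl2, 0 °C to rt
Reagents that add atoms: acetic anhydride, CC(=O)OC(C)=O
Why: DMAP-catalysed O-acylation of the secondary benzylic alcohol breaks no bond at C7 or C8, so both configurations are retained.

**Compound list**

1 | 1-(3,4,5-trimethoxyphenyl)propan-1-one | CCC(=O)c1cc(OC)c(OC)c(OC)c1 | starting material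
2 | rac-2-bromo-1-(3,4,5-trimethoxyphenyl)propan-1-one | CC(Br)C(=O)c1cc(OC)c(OC)c(OC)c1 | intermediate
3 | 4-allyl-2,6-dimethoxyphenol | C=CCc1cc(OC)c(O)c(OC)c1 | starting material
4 | rac-2-(4-allyl-2,6-dimethoxyphenoxy)-1-(3,4,5-trimethoxyphenyl)propan-1-one | C=CCc1cc(OC)c(OC(C)C(=O)c2cc(OC)c(OC)c(OC)c2)c(OC)c1 | intermediate
5 | 2-(4-allyl-2,6-dimethoxyphenoxy)-1-(3,4,5-trimethoxyphenyl)prop-1-en-1-ol (enol of 4, either double-bond geometry, present as its DBU-H+ enolate; not isolated) | C=CCc1cc(OC)c(OC(C)=C(O)c2cc(OC)c(OC)c(OC)c2)c(OC)c1 | intermediate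
6 | (1R,2R)-2-(4-allyl-2,6-dimethoxyphenoxy)-1-(3,4,5-trimethoxyphenyl)propan-1-ol | C=CCc1cc(OC)c(O[C@H](C)[C@H](O)c2cc(OC)c(OC)c(OC)c2)c(OC)c1 | intermediate
7 | (1R,2R)-2-(4-allyl-2,6-dimethoxyphenoxy)-1-(3,4,5-trimethoxyphenyl)propyl acetate | C=CCc1cc(OC)c(O[C@H](C)[C@H](OC(C)=O)c2cc(OC)c(OC)c(OC)c2)c(OC)c1 | target

**Step count**

Total steps: 4. Longest linear sequence: 4 steps (1 → 2 → 4 → 6 → 7).

**Steps most likely to fail**

1. Step 3. Enolisation at C8 may be slower than hydride transfer, so that the mismatched ketone enantiomer is also reduced and erythro alcohol forms. Alternatively, the intrinsic facial preference of the substrate may not match the catalyst, giving poor diastereoselection. The fallback sets C8 from the chiral pool and C7 by catalyst control alone; it sets out from 3 and comes back at 6. Phenol 3 is coupled with commercial ethyl (S)-lactate under Mitsunobu conditions (PPh3, DIAD, THF, 0 °C to rt, inversion) to give ethyl (2R)-2-(4-allyl-2,6-dimethoxyphenoxy)propanoate F1. Treatment with MeNH(OMe)·HCl and i-PrMgCl (THF, −20 °C) should give (2R)-2-(4-allyl-2,6-dimethoxyphenoxy)-N-methoxy-N-methylpropanamide F2. Addition of commercial 3,4,5-trimethoxyphenylmagnesium bromide (THF, 0 °C) should give (2R)-2-(4-allyl-2,6-dimethoxyphenoxy)-1-(3,4,5-trimethoxyphenyl)propan-1-one F3, the single (R)-enantiomer of 4. F3 is reduced with the same (S,S)-Ru catalyst in HCO2H/Et3N 5:2 (acidic, so C8 does not epimerise; the catalyst fixes 7R) to give 6, which enters step 4.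

2. Step 2. SN2 attack of the di-ortho-substituted phenoxide at the secondary carbon may be sluggish, and dehydrobromination to the aryl vinyl ketone may compete. The fallback builds the ether on an ester and forms the aryl ketone bond last; it sets out from 3 and comes back at 4. Phenol 3 is alkylated with racemic ethyl 2-bromopropanoate (K2CO3, DMF, 60 °C) to give rac-ethyl 2-(4-allyl-2,6-dimethoxyphenoxy)propanoate F4. This is converted with MeNH(OMe)·HCl and i-PrMgCl (THF, −20 °C) into rac-2-(4-allyl-2,6-dimethoxyphenoxy)-N-methoxy-N-methylpropanamide F5. Addition of commercial 3,4,5-trimethoxyphenylmagnesium bromide (THF, 0 °C) should give 4, which enters step 3. This path also bypasses step 1.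

3. Step 1. Electrophilic bromination of the electron-rich trimethoxyphenyl ring, or a second bromination at C8, may compete. The fallback replaces halogenation by hypervalent-iodine α-oxidation; it sets out from 1 and comes back at 4. Ketone 1 is treated with [hydroxy(tosyloxy)iodo]benzene (MeCN, reflux) to give rac-1-oxo-1-(3,4,5-trimethoxyphenyl)propan-2-yl 4-methylbenzenesulfonate F6. F6 takes the place of 2 under the conditions of step 2 (3, K2CO3, acetone, reflux) and should give 4.

**Further compounds**

F1 | step 3 | ethyl (2R)-2-(4-allyl-2,6-dimethoxyphenoxy)propanoate | C=CCc1cc(OC)c(O[C@H](C)C(=O)OCC)c(OC)c1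
F2 | step 3 | (2R)-2-(4-allyl-2,6-dimethoxyphenoxy)-N-methoxy-N-methylpropanamide | C=CCc1cc(OC)c(O[C@H](C)C(=O)N(C)OC)c(OC)c1
F3 | step 3 | (2R)-2-(4-allyl-2,6-dimethoxyphenoxy)-1-(3,4,5-trimethoxyphenyl)propan-1-one | C=CCc1cc(OC)c(O[C@H](C)C(=O)c2cc(OC)c(OC)c(OC)c2)c(OC)c1
F4 | step 2 | rac-ethyl 2-(4-allyl-2,6-dimethoxyphenoxy)propanoate | C=CCc1cc(OC)c(OC(C)C(=O)OCC)c(OC)c1
F5 | step 2 | rac-2-(4-allyl-2,6-dimethoxyphenoxy)-N-methoxy-N-methylpropanamide | C=CCc1cc(OC)c(OC(C)C(=O)N(C)OC)c(OC)c1
F6 | step 1 | rac-1-oxo-1-(3,4,5-trimethoxyphenyl)propan-2-yl 4-methylbenzenesulfonate | CC(OS(=O)(=O)c1ccc(C)cc1)C(=O)c1cc(OC)c(OC)c(OC)c1
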